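## Structural features

The target is an achiral 1H-isochromen-1-one. Benzene ring A (C4a, C5–C8, C8a) is fused to an enol-lactone ring (C1 carbonyl, O2, C3, C4) that carries an n-pentyl chain on C3. Ring A has a free hydroxyl on C6 and, on C8, an ether oxygen that links it to a second benzene ring B. In ring B the bridging oxygen sits on C1' between a hydroxyl on C2' and a pentyl chain on C6', and C4' carries a methoxy group. There is no stereocentre and no configurational double bond, so no stereocentres stand next to each other and every problem is one of regio- or chemoselectivity. The fragile parts are the enol lactone (opened by hydroxide or alkoxide, C3=C4 reducible), the two electron-rich phenols, and the methyl ether, which must stay while the two other phenolic oxygens are set free. The real difficulty is the diaryl ether: its ring-B oxygen is flanked by two ortho substituents and its ring-A carbon C8 lies peri to the C1 carbonyl. A second difficulty is to place carbon substituents on the neighbouring atoms C4a and C8a, with oxygen on C6 and C8, without regioisomers. The key step uses the C4a/C8a/C8 triad: C4a and C8a bear the carbons C4 and C1 and C8 bears a heteroatom, so a 3-fluoroaryne spanning C4a–C8a can take up a malonate across the triple bond. Fluorine on C8 serves first as the directing group and later as the leaving group for the ring-B phenoxide.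

## Logic of the disconnections

23 to 22. The two benzyl–oxygen bonds on O6 and O2' are added back. Both phenols must be masked in the base-mediated steps: a free O6 would become a phenoxide that switches off substitution at C8, and a free O2' would compete with O1'. Benzyl is chosen because it can be told apart from the methyl ether on O4'. The gain is that no intermediate has an acidic OH and one final operation frees both. The demand is a cleavage that spares the methyl ether, the enol lactone and C3=C4, which points to a Lewis acid with a cation trap and not to hydrogenolysis.

22 to 14 and 21. The C8–O1' bond is cut. This is the most convergent cut, dividing the molecule into its two aromatic halves. C8 is ortho to the C1 carbonyl, so fluorine there can leave by addition–elimination. In the closed lactone the carbonyl is locked coplanar with ring A, which is why the ether is made after ring closure. The gain is two fragments made independently. The demand is that a 2,6-disubstituted phenoxide attacks a carbon next to C8a under dry base that does not open the lactone.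

14 to 12. The lactone bond O2–C1 is opened to a methyl ester and a ketone enol, and a tert-butoxycarbonyl group is added back on C4. The isocoumarin is the cyclised form of an ortho-(2-oxoalkyl)benzoate (13), and the extra carboxyl on C4 is what allows acylation there. The gain is a benzene with two side chains in place of the heterocycle. The demand is that ester cleavage, decarboxylation and ring closure run under acid mild enough for the benzyl ether and the aryl fluoride.

12 to 10 and 11. The C3–C4 bond is cut. C3 and the pentyl chain together form a six-carbon acyl unit, and C4 is an ester α-carbon. The gain is that all carbons beyond C4 come from commercial 11. The demand is acylation on carbon and only once.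

10 to 6 and 7. The C4a–C4 and C8a–C1 bonds are cut together (forward via 8 and 9). Two carbon substituents on adjacent ring atoms with a heteroatom on the next atom are the retron of an aryne σ-insertion. 7 contains C4, C1 and the removable carboxyl. The gain is that tetrasubstituted ring A is reduced to a benzene carrying fluorine, a benzyloxy group and the aryne-generating pair, with no transition metal. The demand is addition remote from fluorine, migration of the methyl ester only, and a single arylation.

6 to 5, 3, 2 and 1. Cut in turn are the O–S bond, the phenol C–O bond (from C–Br), the C–Si bond (from the C–H between bromine and fluorine) and the benzyl ether C–O bond (from C–F). The silyl group must sit between fluorine and the triflate oxygen. In 2 that carbon is the only one flanked by two halogens, and bromine is a placeholder for oxygen. The gain is commercial 1, whose two fluorines are equivalent. The demand is metalation at the right C–H, survival of an ortho-haloaryllithium, and bromine–lithium exchange with the C–Si bond intact.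

21 to 20 and 19. The C1''–C2'' bond of the pentyl chain is cut as an alkene. A formyl group ortho to the phenol is the simplest handle on C6'. The gain is that four chain carbons come from a phosphonium salt. The demand is saturation of the alkene without hydrogenolysis of the benzyl ether.

19 to 18. The C6'–CHO bond is cut. The phenol has only one free ortho position, so chelation-controlled formylation is unambiguous. The demand is ortho delivery within a metal phenoxide.

18 to 16 and 15. The phenol oxygen on C1' comes from the formyl carbon by oxygen insertion, and the O2'–benzyl bond is cut. In 15 the two future ortho oxygens differ from the start (one OH, one CHO). The benzyl group therefore goes on O2' and the free OH appears on C1' without selective protection of a catechol. The gain is a cheap commercial aldehyde. The demand is aryl and not hydride migration, which the ortho and para alkoxy groups ensure.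

## Other disconnections considered

Alternative 1: Biomimetic closure of ring A and the lactone from pyranone A2.
- Cut: ring A between C4a and C8a, and the lactone bond C1–O2. The ring carbons of A2 become C1, C8a, C8, C7 and C6; its side chain supplies C5, C4a, C4, C3 and the pentyl group.
- Forward key step: an alkoxide opens the pyranone carbonyl. The C8a carbon adds to the C4a ketone, dehydration aromatises ring A with a free OH on C6, and the C3 enol oxygen closes onto C1 to give A1.
- In favour: ring A and the lactone form in one flask without metal, silicon or fluorine, and O6 emerges free. The ring-B oxygen is attached to a pyranone carbon by addition–elimination on a vinylogous acid derivative, which is easier than substitution at the hindered arene carbon C8. On this bond the alternative is better.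
- Against: the opened chain can fold in several ways (Claisen closure of C5 onto the ester, aldol of C7 onto the C3 carbonyl, re-closure to a pyranone), and nothing in A2 enforces the C8a-to-C4a mode. The alkoxide can also expel the aryloxide from the vinylogous carbonate. Making A2 needs acylation of a pyranone polyanion and handling of a 1,3-diketone side chain that itself cyclises.
- Comparison: structurally both plans put the ether next to the carboxyl-bearing carbon; the chosen plan fixes each ring-A position by the polarity that fluorine imposes. Mechanistically both key steps are metal-free anionic cascades ending in an acyl transfer, so they are equal in kind. In step count the alternative would be shorter after 21 if the folding were selective, so it is better on count. It needs 21 just as the chosen plan does.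

Alternative 2: Ring A by pyranone Diels–Alder from A4 and A5.
- Cut: C6–C7 and C4a–C5. Pyranone ester A4 supplies C7, C8, C8a and C4a; ketene acetal A5 supplies C6 and C5.
- Forward key step: inverse-electron-demand [4+2] cycloaddition, decarboxylative cycloreversion of the bridged lactone and loss of one benzyloxy group give A3.
- In favour: the polarity match (nucleophilic CH2 of A5 onto the ring carbon that is β to both carbonyls) fixes the regiochemistry. Ring A arrives with O6 benzylated and the ether is again made at the pyranone stage, which is better than the arene substitution. A3 is an ortho-toluate, so lateral metalation, acylation with a hexanoic acid derivative and cyclisation would reach 22 without a sacrificial carboxyl on C4. That is better in atom economy and equal in step count over that stretch.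
- Against: the 4-aryloxy group is a donor on the diene and the reacting terminus carries a methyl group, so an already sluggish diene is slowed further. A5 must be prepared and is sensitive to acid and moisture. Lateral metalation must choose the ring-A methyl over three other benzylic CH2 groups.
- Comparison: the key step is thermal and pericyclic, whereas the aryne insertion is ionic and runs at room temperature. Overall step count should be about equal.

Alternative 3: Ring B built onto aryloxymalonate A7 from enone A8.
- Cut: C1'–C6' and C2'–C3' of ring B.
- Forward key step: with a potassium alkoxide the malonate anion of A7 adds to the β-carbon of A8, and the methyl ketone enolate closes onto one ester to give cyclohexane-1,3-dione A6.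
- In favour: this is the classical annulation used for 5-alkylresorcinols. No separate ring-B phenol is needed, so the five steps to 21 disappear, which is better. The crowded aryl–O–aryl bond is first made as an aryl–O–alkyl bond, which is easier than the substitution by a hindered phenoxide and better on that bond.
- Against: the alkoxide meets the enol lactone, which it opens. The malonate carbon is tertiary, so the conjugate addition sets a quaternary C1' next to a tertiary C6' and is reversible. After A6 ring B still needs removal of the ester on quaternary C1', dehydrogenation to the arene and O-methylation at O4' in preference to O2', each with its own selectivity problem.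
- Comparison: the chosen plan takes ring B at the aromatic oxidation level with its three oxygens already different. Both key steps are carbanion additions followed by acyl transfer, so they are equal in kind. The saving in fragment steps is offset by the steps after the annulation, so the count is about equal.

Key step: step 5

Remark on the chemistry: the malonate partner is used as the mixed tert-butyl methyl diester 7; the carbon skeletons of both insertion partners and of the product are unchanged, and only the alkyl group on the side-chain carboxyl differs, so that this carboxyl can later be lost under catalytic acid that spares the benzyl ether.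

Remark on the chemistry: the target has no stereocentre; 12 forms as a racemate and 20 as an E/Z mixture, and both elements are erased in the step that follows.

## Steps

Step 1
Reactants: 1 1-bromo-3,5-difluorobenzene
Product: 2 1-(benzyloxy)-3-bromo-5-fluorobenzene
Conditions: BnOH (1.05 equiv), t-BuOK (1.1 equiv), NMP, 0 °C → rt
Reagents that add atoms: benzyl alcohol, OCc1ccccc1
Why: Nucleophilic aromatic substitution (SNAr) of one of two equivalent fluorides, activated inductively by the meta bromine and the second fluorine; the alkoxy group introduced deactivates the ring, so the second fluorine should stay.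

Step 2
Reactants: 2 1-(benzyloxy)-3-bromo-5-fluorobenzene
Product: 3 [4-(benzyloxy)-2-bromo-6-fluorophenyl]trimethylsilane
Conditions: LiN(i-Pr)2 (1.1 equiv), THF, −78 °C, 30 min; Me3SiCl, −78 °C → rt
Reagents that add atoms: chlorotrimethylsilane, C[Si](C)(C)Cl
Why: Ortho-metalation by a lithium amide: the C–H flanked by bromine and fluorine should be the most acidic of the three, since two halogens acidify their common ortho position more than one halogen plus an alkoxy group; at −78 °C the aryllithium should not lose lithium halide and is silylated.

Step 3
Reactants: 3 [4-(benzyloxy)-2-bromo-6-fluorophenyl]trimethylsilane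
Product: 5 5-(benzyloxy)-3-fluoro-2-(trimethylsilyl)phenol, via lithium aryltrimethoxyborate 4 (not isolated)
Conditions: n-BuLi, THF, −78 °C; B(OMe)3, −78 → 0 °C; then AcOH, 30% H2O2, 0 °C → rt
Reagents that add atoms: hydrogen peroxide, OO
Why: Bromine–lithium exchange (faster than any deprotonation at −78 °C; the aryllithium has no ortho leaving group), borylation, and oxidative 1,2-shift of the aryl group from boron to oxygen; the weakly acidic oxidation medium spares the aryl–silicon bond.

Step 4
Reactants: 5 5-(benzyloxy)-3-fluoro-2-(trimethylsilyl)phenol
Product: 6 5-(benzyloxy)-3-fluoro-2-(trimethylsilyl)phenyl trifluoromethanesulfonate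
Conditions: Tf2O, pyridine, CH2Cl2, 0 °C
Reagents that add atoms: trifluoromethanesulfonic anhydride, O=S(=O)(OS(=O)(=O)C(F)(F)F)C(F)(F)F
Why: O-Sulfonylation of the phenol gives the ortho-silylaryl triflate, the standard fluoride-triggered aryne precursor.

Step 5
Reactants: 6 5-(benzyloxy)-3-fluoro-2-(trimethylsilyl)phenyl trifluoromethanesulfonate; 7 tert-butyl methyl propanedioate
Product: 10 methyl 4-(benzyloxy)-2-(2-tert-butoxy-2-oxoethyl)-6-fluorobenzoate, via 5-(benzyloxy)-3-fluorobenzyne 8 (not isolated), via potassium benzocyclobutenolate 9 (not isolated)
Conditions: 7 (1.5 equiv), KF (3 equiv), 18-crown-6 (3 equiv), THF, 0 °C → rt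
Reagents that add atoms: none
Why: Fluoride attacks silicon and the aryl anion expels triflate, a far better leaving group than the fluoride on its other side, to give aryne 8; fluoride also deprotonates 7. The malonate carbanion adds to the aryne carbon remote from fluorine (future C4a), because the C–F bond distorts the triple bond and stabilises inductively the negative charge that develops on the carbon next to it (future C8a); the benzyloxy group, meta and para to the two aryne carbons, has no comparable influence. The aryl anion then adds to the neighbouring methyl ester carbonyl (4-exo-trig) to give benzocyclobutenolate 9, whose fragmentation breaks the former malonate C–C bond and releases the stabilised tert-butyl arylacetate enolate; protonation gives 10, so C4a–C4 and C8a–C1 are formed in one operation. The closest known reaction type is the fluoride-induced acyl-alkylation (σ-insertion) of arynes with malonates and β-keto esters, which includes 3-halo- and 3-alkoxyarynes. No ring of the product is closed and no stereocentre is formed; the two stereocentres of 9 vanish on ring opening. Three selectivities are needed: the regiochemistry of addition, secured by fluorine; migration of the methoxycarbonyl and not the tert-butoxycarbonyl group, secured by the much slower attack on the hindered tert-butyl ester; and single arylation, secured by an excess of 7, which is far more acidic than 10.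

Step 6
Reactants: 10 methyl 4-(benzyloxy)-2-(2-tert-butoxy-2-oxoethyl)-6-fluorobenzoate; 11 hexanoyl chloride
Product: 12 methyl 4-(benzyloxy)-2-(1-tert-butoxy-1,3-dioxooctan-2-yl)-6-fluorobenzoate (racemic, keto–enol mixture)
Conditions: LiN(SiMe3)2 (2.1 equiv), THF, −78 °C; 11 (1.05 equiv), −78 → 0 °C
Reagents that add atoms: none
Why: Claisen-type C-acylation of the lithium enolate of a tert-butyl arylacetate by an acid chloride; the second equivalent of base converts the more acidic β-keto ester into its enolate and so prevents a second acylation. The new stereocentre on C4 is not controlled and is removed in step 7.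

Step 7
Reactants: 12 methyl 4-(benzyloxy)-2-(1-tert-butoxy-1,3-dioxooctan-2-yl)-6-fluorobenzoate
Product: 14 6-(benzyloxy)-8-fluoro-3-pentyl-1H-isochromen-1-one, via keto ester 13 (not isolated)
Conditions: TsOH·H2O (0.2 equiv), toluene, 110 °C
Reagents that add atoms: none
Why: Acid-catalysed loss of isobutene from the tert-butyl β-keto ester and decarboxylation give ketone 13, whose enol oxygen attacks the ortho methyl ester (6-exo-trig acyl substitution, loss of methanol) to close the enol lactone. Catalytic sulfonic acid in toluene should leave the aryl benzyl ether and the aryl fluoride untouched.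

Step 8
Reactants: 15 2-hydroxy-4-methoxybenzaldehyde
Product: 16 2-(benzyloxy)-4-methoxybenzaldehyde
Conditions: BnBr, K2CO3, DMF, rt
Reagents that add atoms: benzyl bromide, BrCc1ccccc1
Why: Williamson etherification of the phenol; it places the benzyl group on the oxygen that becomes O2'.

Step 9
Reactants: 16 2-(benzyloxy)-4-methoxybenzaldehyde
Product: 18 2-(benzyloxy)-4-methoxyphenol, via aryl formate 17 (not isolated)
Conditions: mCPBA, CH2Cl2, 0 °C → rt; then K2CO3, MeOH, rt
Reagents that add atoms: 3-chloroperoxybenzoic acid, OOC(=O)c1cccc(Cl)c1
Why: Baeyer–Villiger (Dakin-type) oxidation: the aryl group migrates in preference to hydride because the ring carries ortho and para alkoxy donors; mild methanolysis of formate 17 frees the phenol.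

Step 10
Reactants: 18 2-(benzyloxy)-4-methoxyphenol
Product: 19 3-(benzyloxy)-2-hydroxy-5-methoxybenzaldehyde
Conditions: MgCl2, Et3N, (CH2O)n, MeCN, 80 °C
Reagents that add atoms: formaldehyde (as paraformaldehyde), C=O
Why: Magnesium-phenoxide-mediated ortho-formylation (Casnati–Skattebøl type): formaldehyde is delivered within the chelate to the only free ortho position, and the benzylic alkoxide is oxidised by a second formaldehyde.

Step 11
Reactants: 19 3-(benzyloxy)-2-hydroxy-5-methoxybenzaldehyde
Product: 20 2-(benzyloxy)-4-methoxy-6-[(1Z)-pent-1-en-1-yl]phenol (Z expected as main isomer, E/Z mixture acceptable)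
Conditions: n-BuPPh3Br (2.5 equiv), t-BuOK (2.5 equiv), THF, 0 °C → rt
Reagents that add atoms: butyltriphenylphosphonium bromide, CCCC[P+](c1ccccc1)(c1ccccc1)c1ccccc1.[Br-]
Why: Wittig olefination with an unstabilised ylide; one equivalent is consumed by the phenol and the phenoxide aldehyde still reacts. The alkene geometry does not matter because the double bond is saturated next.

Step 12
Reactants: 20 2-(benzyloxy)-4-methoxy-6-[(1Z)-pent-1-en-1-yl]phenol
Product: 21 2-(benzyloxy)-4-methoxy-6-pentylphenol
Conditions: H2 (1 atm), RhCl(PPh3)3 (5 mol%), toluene/EtOH, rt
Reagents that add atoms: none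
Why: Homogeneous hydrogenation of the disubstituted alkene; this rhodium catalyst does not hydrogenolyse aryl benzyl ethers.

Step 13
Reactants: 14 6-(benzyloxy)-8-fluoro-3-pentyl-1H-isochromen-1-one; 21 2-(benzyloxy)-4-methoxy-6-pentylphenol
Product: 22 6-(benzyloxy)-8-[2-(benzyloxy)-4-methoxy-6-pentylphenoxy]-3-pentyl-1H-isochromen-1-one
Conditions: Cs2CO3 (1.5 equiv), 4 Å MS, DMSO, 100 °C, Ar
Reagents that add atoms: none
Why: SNAr (addition–elimination) of fluoride by the electron-rich phenoxide: the anionic adduct is stabilised by the C1 lactone carbonyl, which is ortho to C8 and held coplanar with ring A, and fluoride is the best leaving group for this mechanism. Only O1' of 21 is free and O6 is capped, so no second phenoxide competes and ring A is not deactivated; dry conditions protect the lactone.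

Step 14
Reactants: 22 6-(benzyloxy)-8-[2-(benzyloxy)-4-methoxy-6-pentylphenoxy]-3-pentyl-1H-isochromen-1-one
Product: 23 6-hydroxy-8-(2-hydroxy-4-methoxy-6-pentylphenoxy)-3-pentyl-1H-isochromen-1-one
Conditions: BCl3, C6HMe5, CH2Cl2, −78 °C; MeOH quench
Reagents that add atoms: none
Why: Lewis-acid cleavage of both aryl benzyl ethers, with the benzyl cation trapped by pentamethylbenzene (Friedel–Crafts) so that it cannot alkylate ring B. The methyl ether (no chelating neighbour), the lactone and C3=C4 should not react at −78 °C.

## Compound list

1 | 1-bromo-3,5-difluorobenzene | Fc1cc(F)cc(Br)c1 | starting material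
2 | 1-(benzyloxy)-3-bromo-5-fluorobenzene | Fc1cc(Br)cc(OCc2ccccc2)c1 | intermediate
3 | [4-(benzyloxy)-2-bromo-6-fluorophenyl]trimethylsilane | C[Si](C)(C)c1c(F)cc(OCc2ccccc2)cc1Br | intermediate
4 | lithium [5-(benzyloxy)-3-fluoro-2-(trimethylsilyl)phenyl]trimethoxyborate (not isolated) | [Li+].CO[B-](OC)(OC)c1cc(OCc2ccccc2)cc(F)c1[Si](C)(C)C | intermediate
5 | 5-(benzyloxy)-3-fluoro-2-(trimethylsilyl)phenol | C[Si](C)(C)c1c(F)cc(OCc2ccccc2)cc1O | intermediate
6 | 5-(benzyloxy)-3-fluoro-2-(trimethylsilyl)phenyl trifluoromethanesulfonate | C[Si](C)(C)c1c(F)cc(OCc2ccccc2)cc1OS(=O)(=O)C(F)(F)F | intermediate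
7 | tert-butyl methyl propanedioate | COC(=O)CC(=O)OC(C)(C)C | starting material
8 | 5-(benzyloxy)-3-fluorobenzyne (not isolated) | FC1=CC(OCc2ccccc2)=CC#C1 | intermediate
9 | potassium 3-(benzyloxy)-8-(tert-butoxycarbonyl)-5-fluoro-7-methoxybicyclo[4.2.0]octa-1,3,5-trien-7-olate (mixture of diastereomers, not isolated) | [K+].COC1([O-])C(C(=O)OC(C)(C)C)c2cc(OCc3ccccc3)cc(F)c21 | intermediate
10 | methyl 4-(benzyloxy)-2-(2-tert-butoxy-2-oxoethyl)-6-fluorobenzoate | COC(=O)c1c(F)cc(OCc2ccccc2)cc1CC(=O)OC(C)(C)C | intermediate
11 | hexanoyl chloride | CCCCCC(Cl)=O | starting material
12 | methyl 4-(benzyloxy)-2-(1-tert-butoxy-1,3-dioxooctan-2-yl)-6-fluorobenzoate (racemic) | CCCCCC(=O)C(C(=O)OC(C)(C)C)c1cc(OCc2ccccc2)cc(F)c1C(=O)OC | intermediate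
13 | methyl 4-(benzyloxy)-2-fluoro-6-(2-oxoheptyl)benzoate (not isolated) | CCCCCC(=O)Cc1cc(OCc2ccccc2)cc(F)c1C(=O)OC | intermediate
14 | 6-(benzyloxy)-8-fluoro-3-pentyl-1H-isochromen-1-one | CCCCCc1cc2cc(OCc3ccccc3)cc(F)c2c(=O)o1 | intermediate
15 | 2-hydroxy-4-methoxybenzaldehyde | COc1ccc(C=O)c(O)c1 | starting material
16 | 2-(benzyloxy)-4-methoxybenzaldehyde | COc1ccc(C=O)c(OCc2ccccc2)c1 | intermediate
17 | 2-(benzyloxy)-4-methoxyphenyl formate (not isolated) | COc1ccc(OC=O)c(OCc2ccccc2)c1 | intermediate
18 | 2-(benzyloxy)-4-methoxyphenol | COc1ccc(O)c(OCc2ccccc2)c1 | intermediate
19 | 3-(benzyloxy)-2-hydroxy-5-methoxybenzaldehyde | COc1cc(C=O)c(O)c(OCc2ccccc2)c1 | intermediate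
20 | 2-(benzyloxy)-4-methoxy-6-[(1Z)-pent-1-en-1-yl]phenol (Z drawn, E/Z mixture) | CCC/C=C\c1cc(OC)cc(OCc2ccccc2)c1O | intermediate
21 | 2-(benzyloxy)-4-methoxy-6-pentylphenol | CCCCCc1cc(OC)cc(OCc2ccccc2)c1O | intermediate
22 | 6-(benzyloxy)-8-[2-(benzyloxy)-4-methoxy-6-pentylphenoxy]-3-pentyl-1H-isochromen-1-one | CCCCCc1cc2cc(OCc3ccccc3)cc(Oc3c(OCc4ccccc4)cc(OC)cc3CCCCC)c2c(=O)o1 | intermediate
23 | 6-hydroxy-8-(2-hydroxy-4-methoxy-6-pentylphenoxy)-3-pentyl-1H-isochromen-1-one | CCCCCc1cc2cc(O)cc(Oc3c(O)cc(OC)cc3CCCCC)c2c(=O)o1 | target

## Step count and least certain steps

Total: 14 steps. Longest linear sequence: 9 steps (steps 1–7, 13 and 14); the ring-B branch (steps 8–12) joins at step 13.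

Step 5 (key step). The likeliest failure is proton transfer to the aryl anion outrunning the four-membered ring closure, because 7 and the malonate C–H of the first adduct are both acidic and close by. The malonate would then be arylated with no carboxyl group moving to C8a. Migration of the tert-butoxycarbonyl group or a second arylation would cost material in the same way. Fallback: set out from 2, metalate as in step 2 (LiN(i-Pr)2, THF, −78 °C) and add the aryllithium to excess ClCO2Me to obtain methyl 4-(benzyloxy)-2-bromo-6-fluorobenzoate F1. Coupling of the bromide with the Reformatsky reagent BrZnCH2CO2t-Bu (Pd2(dba)3, XPhos, THF, 65 °C) should give 10, where the route is rejoined. C8a–C1 is then made by carboxylation and C4a–C4 by palladium-catalysed arylation of an ester enolate equivalent.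

Step 13. Attack of a 2,6-disubstituted phenoxide on a carbon activated by a single lactone carbonyl may be slow. At the temperature needed, opening of the enol lactone by traces of hydroxide can overtake it. Fallback: make the ether before the lactone. Set out from 10 and 21 (Cs2CO3, DMSO, 120 °C; the open-chain diester has no lactone to lose and tolerates harder conditions) to obtain methyl 4-(benzyloxy)-2-[2-(benzyloxy)-4-methoxy-6-pentylphenoxy]-6-(2-tert-butoxy-2-oxoethyl)benzoate F2. Acylate with 11 as in step 6 to methyl 4-(benzyloxy)-2-[2-(benzyloxy)-4-methoxy-6-pentylphenoxy]-6-(1-tert-butoxy-1,3-dioxooctan-2-yl)benzoate F3, then treat with catalytic TsOH as in step 7. The route is rejoined at 22.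

Step 2. Metalation may occur at a C–H next to the benzyloxy group (helped by lithium coordination) instead of between the halogens. The aryllithium may also lose lithium halide to an aryne, or bromine may migrate. Fallback: fix the position by electrophilic substitution instead of C–H acidity. From 2, NBS in MeCN should brominate para to the benzyloxy group and give 5-(benzyloxy)-1,2-dibromo-3-fluorobenzene F4. The bromine flanked by fluorine and bromine is the one expected to undergo halogen–magnesium exchange (i-PrMgCl·LiCl, THF, −40 °C), and Me3SiOTf then gives 3, where the route is rejoined.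

Step 7. The enol of the β-keto ester may close onto the methyl ester before the tert-butyl group is lost. The carboxyl group would then sit on C4 of a finished isocoumarin and leave only under forcing acid, which the benzyl ether may not survive. Fallback: make ketone 13 before any lactone can form. From 10, CF3CO2H in CH2Cl2 at rt gives [5-(benzyloxy)-3-fluoro-2-(methoxycarbonyl)phenyl]acetic acid F5. Its dianion (LiN(i-Pr)2, 3 equiv, THF, −78 °C) is acylated with 11, and the β-keto acid should decarboxylate on acidic work-up at rt to give 13. Catalytic TsOH in toluene then closes 13 to 14, where the route is rejoined.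

Step 12. Saturation of the β-alkylstyrene may be slow or incomplete, and a more active catalyst would risk hydrogenolysis of the aryl benzyl ether. Fallback avoiding both the alkene and hydrogen: from 19, n-BuMgBr (2.5 equiv, THF, 0 °C) gives 2-(benzyloxy)-6-(1-hydroxypentyl)-4-methoxyphenol F6 (racemic). Et3SiH and CF3CO2H in CH2Cl2 at 0 °C should ionise the ortho-hydroxybenzylic alcohol and reduce the cation to 21, where the route is rejoined.

## Further compounds

F1 | step 5 | methyl 4-(benzyloxy)-2-bromo-6-fluorobenzoate | COC(=O)c1c(F)cc(OCc2ccccc2)cc1Br
F2 | step 13 | methyl 4-(benzyloxy)-2-[2-(benzyloxy)-4-methoxy-6-pentylphenoxy]-6-(2-tert-butoxy-2-oxoethyl)benzoate | CCCCCc1cc(OC)cc(OCc2ccccc2)c1Oc1cc(OCc2ccccc2)cc(CC(=O)OC(C)(C)C)c1C(=O)OC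
F3 | step 13 | methyl 4-(benzyloxy)-2-[2-(benzyloxy)-4-methoxy-6-pentylphenoxy]-6-(1-tert-butoxy-1,3-dioxooctan-2-yl)benzoate (racemic) | CCCCCC(=O)C(C(=O)OC(C)(C)C)c1cc(OCc2ccccc2)cc(Oc2c(OCc3ccccc3)cc(OC)cc2CCCCC)c1C(=O)OC
F4 | step 2 | 5-(benzyloxy)-1,2-dibromo-3-fluorobenzene | Fc1cc(OCc2ccccc2)cc(Br)c1Br
F5 | step 7 | [5-(benzyloxy)-3-fluoro-2-(methoxycarbonyl)phenyl]acetic acid | COC(=O)c1c(F)cc(OCc2ccccc2)cc1CC(=O)O
F6 | step 12 | 2-(benzyloxy)-6-(1-hydroxypentyl)-4-methoxyphenol (racemic) | CCCCC(O)c1cc(OC)cc(OCc2ccccc2)c1O
A1 | alternative 1 | 8-[2-(benzyloxy)-4-methoxy-6-pentylphenoxy]-6-hydroxy-3-pentyl-1H-isochromen-1-one | CCCCCc1cc2cc(O)cc(Oc3c(OCc4ccccc4)cc(OC)cc3CCCCC)c2c(=O)o1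
A2 | alternative 1 | 4-[2-(benzyloxy)-4-methoxy-6-pentylphenoxy]-6-(2,4-dioxononyl)-2H-pyran-2-one | CCCCCC(=O)CC(=O)Cc1cc(Oc2c(OCc3ccccc3)cc(OC)cc2CCCCC)cc(=O)o1
A3 | alternative 2 | methyl 4-(benzyloxy)-2-[2-(benzyloxy)-4-methoxy-6-pentylphenoxy]-6-methylbenzoate | CCCCCc1cc(OC)cc(OCc2ccccc2)c1Oc1cc(OCc2ccccc2)cc(C)c1C(=O)OC
A4 | alternative 2 | methyl 4-[2-(benzyloxy)-4-methoxy-6-pentylphenoxy]-2-methyl-6-oxo-6H-pyran-3-carboxylate | COC(=O)c1c(C)oc(=O)cc1Oc1c(OCc2ccccc2)cc(OC)cc1CCCCC
A5 | alternative 2 | 1,1-bis(benzyloxy)ethene | C=C(OCc1ccccc1)OCc1ccccc1
A6 | alternative 3 | methyl 1-{[6-(benzyloxy)-1-oxo-3-pentyl-1H-isochromen-8-yl]oxy}-2,4-dioxo-6-pentylcyclohexane-1-carboxylate (mixture of diastereomers) | COC(=O)C1(Oc2cc(OCc3ccccc3)cc3cc(CCCCC)oc(=O)c23)C(CCCCC)CC(=O)CC1=O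
A7 | alternative 3 | dimethyl 2-{[6-(benzyloxy)-1-oxo-3-pentyl-1H-isochromen-8-yl]oxy}propanedioate | COC(=O)C(Oc1cc(OCc2ccccc2)cc2cc(CCCCC)oc(=O)c12)C(=O)OC
A8 | alternative 3 | (3E)-non-3-en-2-one | CCCCC/C=C/C(C)=O
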